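Thursday's percentage loss of starting material per second, as read, stands to Tuesday's at 1.03, although Thursday's charge is 2.00 times Tuesday's.

| setting | Thursday's | Tuesday's | flask |
|---|---|---|---|
| starting material | 0.20 mM | 0.10 mM | 0.20 mM |
| second substrate | 1 equiv | 1 equiv | 1.00 equiv |
| solid reagent | 1.5 equiv | 1.5 equiv | 1.50 equiv |
| remark | the very flask that is asked about, followed so far | run made earlier |  |
| time |  |  | 3.0 min |

- Thursday's (time / s: target / %, starting material / %): 10.0: 4.2, 95.7; 12.0: 5.8, 94.2; 20.0: 9.4, 88.6; 30.0: 12.2, 82.0; 40.0: 14.5, 76.7
- Tuesday's (time / min: target / %, starting material / %): 0.200: 6.8, 93.2; 0.667: 16.8, 77.9; 1.00: 15.9, 74.8; 1.50: 10.8, 74.8; 2.50: 5.7, 75.2; 3.00: 5.4, 75.1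

(standard deviation of a reading: 0.5 percentage points)

* how much target there is at 3.0 min, in percent of the starting material charged
* concentration of partner in solution at 3.0 min, in percent of saturation

1. Tuesday's starting material falls in a straight line, then stands near 75.1 %. I divide Tuesday's loss by Thursday's rate and get the solid clock, my estimate of how long Tuesday's solid reagent lasts, taking that stop as its end: 0.712 min.

2. Extreme one: solid reagent dissolves in proportion to what is left. Thursday's flask then keeps Tuesday's clock. If it also reads like Tuesday at the asked time, I expect 5.4 % target.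

3. Extreme two: solid reagent dissolves at a fixed rate in mM per minute, zero order in the solid. Thursday's clock then doubles to 1.42 min. If target then falls at Tuesday's pace, the time left after it places Thursday's flask between Tuesday's readings at 1.50 min and 2.50 min, which gives 6.78 %.

4. The like percentage rates favour extreme one. But Tuesday's line stops sharply instead of fading, so I lean to extreme two and commit to that figure.

The forecast gives 4.8 % target (2.5 % to 7.5 %) and partner at 5 % of saturation (0 % to 60 %), saying “Partner should be nearly gone”.

The flask gives 4.53 % target and partner at 13.9 % of saturation.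

    2 partner → homo dimer (k = 430 M⁻¹ s⁻¹)
    solid reagent ⇌ partner, rate k2*(cs2 - [partner]) while solid is left; crystals form when [partner] > cs2 (solubility = 0.0940 mM, k = 0.0630 s⁻¹)
    starting material + partner ⇌ target (K = 5900 M⁻¹, k = 250 M⁻¹ s⁻¹)
    starting material + target → side product (k = 82.0 M⁻¹ s⁻¹)
    second substrate + partner ⇌ second product (K = 42000 M⁻¹, k = 6.10 M⁻¹ s⁻¹)

Thursday's target stands 2.2 percentage points under my figure. Its solid reagent still holds 7.34 % of its charge at 1.50 min, later than my doubled clock, and 0 % at 2.00 min. Its target goes from 11.2 % at 2.00 min to 4.53 % at 3.00 min, while Tuesday's readings go from 10.8 % at 1.50 min to 5.7 % at 2.50 min. A flask with 0.34 mM of starting material at the same equivalents has a reckoned clock of 2.42 min. At 3.00 min that flask holds 0 % solid reagent and 8.25 % target.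

The numbers in the tables are simulated for an exercise, noise included.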